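**Retrosynthetic overview**
1. Target 18 ⇒ hydroxy acetate aldehyde 17. Ring B (seven-membered, C6–C7 bond) and ring C (tetrahydrofuran, O–C11 bond) close together in one aldehyde-initiated cation–olefin cyclisation of a Z-alkene.
2. The tertiary acetate comes from acetolysis of the (R)-epoxide of 16. Ring A (cyclopentene) ⇒ gold-catalysed 5-endo-dig closure of alkynyl silyl enol ether 15.
3. 15 ⇒ allyl chloride 6 + a CH2 linchpin (C8) + Z-alkenyl iodide 13.
4. 6 ⇒ Eschenmoser–Tanabe fragmentation of (S)-carvone oxide, which supplies C1. 13 ⇒ carbocupration of propyne (Z geometry), then Shi epoxidation (C14).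
5. Ring order: the carvone ring is opened, then ring A forms, then rings B and C form together.

Assumption: the SMILES is taken literally, that is a trans-fused hydroazulene with (1R,5S,6S,7R,11S,14R) in prenylguaiane numbering (C1/C5 ring fusion, C6 carbinol, C7 side-chain carbon, C10 methylene carbon, C11/C14 tetrahydrofuran carbons, C15 acetoxy carbon).

Step 1
Reactants: 1 (S)-(+)-carvone
Product: 2 (1S,4S,6S)-1-methyl-4-(prop-1-en-2-yl)-7-oxabicyclo[4.1.0]heptan-2-one
Conditions: 30% H2O2, NaOH (cat.), MeOH, 0 °C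
Reagents that add atoms: hydrogen peroxide, OO
Why: Weitz–Scheffer nucleophilic epoxidation touches only the enone alkene, and hydroperoxide adds anti to the isopropenyl group; the two new centres are erased again in step 3.

Step 2
Reactants: 2 carvone oxide
Product: 3 (1S,4S,6S)-4-(3-chloroprop-1-en-2-yl)-1-methyl-7-oxabicyclo[4.1.0]heptan-2-one
Conditions: Ca(OCl)2, CO2 (s), CH2Cl2–H2O, 0 °C
Reagents that add atoms: calcium hypochlorite (delivers Cl via HOCl), [Ca+2].[O-]Cl.[O-]Cl
Why: Ene-type allylic chlorination by HOCl of the only remaining alkene shifts the double bond and gives the 2-(chloromethyl)allyl unit (C9, C10 and the future exocyclic CH2) without touching a stereocentre.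

Step 3
Reactants: 3 chloro epoxy ketone
Product: 5 (3R)-3-(3-chloroprop-1-en-2-yl)hept-5-ynal, via tosylhydrazone 4 (not isolated)
Conditions: TsNHNH2, AcOH–CH2Cl2 (1:1), −20 °C → rt
Reagents that add atoms: none
Why: Eschenmoser–Tanabe fragmentation of the α,β-epoxy hydrazone gives the methyl-capped alkyne (C3≡C4) and the aldehyde (C6), while carvone C5 is untouched and becomes C1 (R).

Step 4
Reactants: 5 chloro alkynal
Product: 6 tert-butyl{[(1Z,3R)-3-(3-chloroprop-1-en-2-yl)hept-1-en-5-yn-1-yl]oxy}dimethylsilane (Z major; the E isomer is equally usable)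
Conditions: TBSOTf, Et3N, CH2Cl2, 0 °C
Reagents that add atoms: tert-butyldimethylsilyl triflate, CC(C)(C)[Si](C)(C)OS(=O)(=O)C(F)(F)F
Why: Soft enolisation and O-silylation masks the aldehyde for the zinc chemistry and installs the carbon nucleophile (C5) needed in step 8.

Step 5
Reactants: 7 5-bromo-2-methylpent-2-ene; 8 propyne
Product: 12 (1Z)-1-iodo-2,6-dimethylhepta-1,5-diene, via Grignard reagent 9 (not isolated), via alkylcopper 10 (not isolated), via alkenylcopper 11 (not isolated)
Conditions: Mg, Et2O; CuBr·SMe2, Me2S–Et2O, −45 °C; 8, −25 °C; I2, THF, −50 → 0 °C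
Reagents that add atoms: iodine, II
Why: Normant carbocupration adds the alkyl group and copper syn across propyne (alkyl to the internal carbon), and iodinolysis with retention gives the Z-trisubstituted C7=C11 unit.

Step 6
Reactants: 12 Z-alkenyl iodide
Product: 13 (3R)-3-[(3Z)-4-iodo-3-methylbut-3-en-1-yl]-2,2-dimethyloxirane
Conditions: D-fructose-derived Shi ketone (30 mol %), KHSO5 (Oxone), K2CO3, Na2B4O7–Na2EDTA buffer, Bu4NHSO4, MeCN–DMM, 0 °C
Reagents that add atoms: potassium peroxymonosulfate, [K+].[O-]S(=O)(=O)OO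
Why: Shi asymmetric epoxidation through the spiro dioxirane transition state gives the R epoxide (C14), and the iodoalkene is too electron-poor to react.

Step 7
Reactants: 6 allyl chloride silyl enol ether; 13 epoxy alkenyl iodide
Product: 15 TBS (Z)-enol ether of (3R)-3-{(5Z)-8-[(2R)-3,3-dimethyloxiran-2-yl]-6-methylocta-1,5-dien-2-yl}hept-5-ynal, via homoallylzinc iodide 14 (not isolated)
Conditions: CH2(ZnI)2, Pd2(dba)3 (2.5 mol %), P[3,5-(CF3)2C6H3]3 (10 mol %), THF, 25 °C; then 13, PdCl2(dppf) (5 mol %), 40 °C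
Reagents that add atoms: bis(iodozincio)methane, I[Zn]C[Zn]I
Why: Sequential Negishi-type coupling of the geminal dizinc linchpin: the π-allyl complex of zerovalent palladium (both termini equivalent) takes one C–Zn bond, and the remaining primary alkylzinc couples with the alkenyl iodide with retention of the Z geometry, inserting C8.

Step 8
Reactants: 15 alkynyl silyl enol ether
Product: 16 (1S,5R)-5-{(5Z)-8-[(2R)-3,3-dimethyloxiran-2-yl]-6-methylocta-1,5-dien-2-yl}-2-methylcyclopent-2-ene-1-carbaldehyde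
Conditions: Ph3PAuNTf2 (2 mol %), 2,6-di-tert-butylpyridine (5 mol %), CH2Cl2–H2O (10:1), rt
Reagents that add atoms: none
Why: In this gold-catalysed 5-endo-dig carbocyclisation of a silyl enol ether (Conia-ene type), C5 attacks the gold-activated C4 and protodeauration leaves the C3=C4 alkene out of conjugation; the conformer that minimises A(1,3) strain (H-1 in the enol ether plane) puts the formyl group trans to the C1 side chain and sets C5 (S).

Step 9
Reactants: 16 epoxy aldehyde
Product: 18 target CNP0302132.4, via hydroxy acetate 17 (not isolated)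
Conditions: AcOH, 23 °C; evaporate (toluene); SnCl4 (30 mol %), CH2Cl2 (5 mM), −78 → −40 °C
Reagents that add atoms: acetic acid, CC(=O)O
Why: Proposed new method: acetic acid first opens the epoxide at its tertiary carbon (C15–OAc; the C14–O bond and the R configuration are kept) to give 17; SnCl4 then activates the aldehyde, the Z-alkene attacks C6 through its less substituted carbon C7 (ring B) while the C14 hydroxyl adds to the developing tertiary C11 cation from the opposite face (ring C); this anti addition to the Z-alkene links C7 (R) to C11 (S), the envelope with both large groups pseudo-equatorial (2,5-cis tetrahydrofuran) relays C14 to C11/C7, the tin-bound oxygen sits on the H-5 side away from the tether and gives 6S, and the trans C1/C5 relationship is carried over and blocks closure onto the C10 methylene (it would need a trans-bicyclo[3.3.0]octane); the proton freed from O14 ends on O6, so the step is an isomerisation of 17; closest known reaction types are the aldehyde- or acetal-initiated Prins/Johnson cation–olefin polycyclisation with Stork–Eschenmoser anti addition and hydroxyl-terminated polyene cyclisation.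

**Compound list**
1 | (S)-(+)-carvone | CC1=CC[C@@H](CC1=O)C(C)=C | starting material
2 | (1S,4S,6S)-1-methyl-4-(prop-1-en-2-yl)-7-oxabicyclo[4.1.0]heptan-2-one | C=C(C)[C@H]1C[C@@H]2O[C@]2(C)C(=O)C1 | intermediate
3 | (1S,4S,6S)-4-(3-chloroprop-1-en-2-yl)-1-methyl-7-oxabicyclo[4.1.0]heptan-2-one | C=C(CCl)[C@H]1C[C@@H]2O[C@]2(C)C(=O)C1 | intermediate
4 | tosylhydrazone of 3 | C=C(CCl)[C@H]1C[C@@H]2O[C@]2(C)C(=NNS(=O)(=O)c3ccc(C)cc3)C1 | intermediate
5 | (3R)-3-(3-chloroprop-1-en-2-yl)hept-5-ynal | O=CC[C@@H](CC#CC)C(=C)CCl | intermediate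
6 | TBS (Z)-enol ether of 5 | CC(C)(C)[Si](C)(C)O/C=C\[C@@H](CC#CC)C(=C)CCl | intermediate
7 | 5-bromo-2-methylpent-2-ene | CC(C)=CCCBr | starting material
8 | propyne | CC#C | starting material
9 | (4-methylpent-3-en-1-yl)magnesium bromide | CC(C)=CCC[Mg]Br | intermediate
10 | (4-methylpent-3-en-1-yl)copper | CC(C)=CCC[Cu] | intermediate
11 | [(1Z)-2,6-dimethylhepta-1,5-dien-1-yl]copper | [Cu]/C=C(/C)CCC=C(C)C | intermediate
12 | (1Z)-1-iodo-2,6-dimethylhepta-1,5-diene | I/C=C(/C)CCC=C(C)C | intermediate
13 | (3R)-3-[(3Z)-4-iodo-3-methylbut-3-en-1-yl]-2,2-dimethyloxirane | I/C=C(/C)CC[C@H]1OC1(C)C | intermediate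
14 | homoallylzinc iodide (6 with CH2CH2ZnI in place of CH2Cl) | CC(C)(C)[Si](C)(C)O/C=C\[C@@H](CC#CC)C(=C)CC[Zn]I | intermediate
15 | TBS (Z)-enol ether of (3R)-3-{(5Z)-8-[(2R)-3,3-dimethyloxiran-2-yl]-6-methylocta-1,5-dien-2-yl}hept-5-ynal | CC(C)(C)[Si](C)(C)O/C=C\[C@@H](CC#CC)C(=C)CC/C=C(/C)CC[C@H]1OC1(C)C | intermediate
16 | (1S,5R)-5-{(5Z)-8-[(2R)-3,3-dimethyloxiran-2-yl]-6-methylocta-1,5-dien-2-yl}-2-methylcyclopent-2-ene-1-carbaldehyde | O=C[C@@H]1C(C)=CC[C@H]1C(=C)CC/C=C(/C)CC[C@H]2OC2(C)C | intermediate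
17 | (1S,5R)-5-[(5Z,9R)-10-acetoxy-9-hydroxy-6,10-dimethylundeca-1,5-dien-2-yl]-2-methylcyclopent-2-ene-1-carbaldehyde | O=C[C@@H]1C(C)=CC[C@H]1C(=C)CC/C=C(/C)CC[C@@H](O)C(C)(C)OC(C)=O | intermediate
18 | CNP0302132.4, (1R,5S,6S,7R,11S,14R) | C=C1CC[C@@H]([C@]2(C)CC[C@H](C(C)(C)OC(C)=O)O2)[C@@H](O)[C@@H]2C(C)=CC[C@@H]12 | target

**Step count and risks**
Total steps: 9. Longest linear sequence: 7 (steps 1–4 and 7–9).

**Step 9 (most likely to fail).** The seven-membered closure may stop at the ene product. It may also lose the anti stereospecificity or give the wrong face at C6/C7, and acyl migration in 17 competes. The fallback sets out from 16 and comes back at 18, closing the two rings one after the other. 16 is opened with AcOH to 17 as before. Ring B is then closed alone by a Me2AlCl-promoted intramolecular carbonyl-ene reaction (CH2Cl2, −78 °C) to the hydroazulen-6-ol carrying a C11 methylene side chain F1. Ring C is closed by 5-exo iodoetherification (I2, NaHCO3, MeCN, 0 °C) to the iodomethyl tetrahydrofuran F2. Radical deiodination with (Me3Si)3SiH and AIBN (toluene, 80 °C) then gives 18.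

**Step 7.** The first coupling of the dizinc reagent may go twice, or the epoxide may suffer from the zinc halides. The fallback sets out from 1 and comes back at 14, bringing in C8 by a formaldehyde ene reaction instead of the linchpin.
- Carvone reacts with (CH2O)n and Me2AlCl to give the homoallylic alcohol (5S)-5-(4-hydroxybut-1-en-2-yl)-2-methylcyclohex-2-en-1-one F3.
- I2, PPh3 and imidazole convert it into the iodide (5S)-5-(4-iodobut-1-en-2-yl)-2-methylcyclohex-2-en-1-one F4.
- H2O2 and NaOH give the iodo epoxy ketone F5.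
- TsNHNH2 in AcOH–CH2Cl2 leads through the iodo tosylhydrazone F6 to (3R)-3-(4-iodobut-1-en-2-yl)hept-5-ynal F7.
- TBSOTf and Et3N give the iodo silyl enol ether F8.
- Zinc insertion (Zn, LiCl, THF) gives 14, which is coupled with 13 as in the second half of step 7.

**Step 8.** The epoxide may be opened by the cationic gold complex, or the 1,5-enyne formed by the C10 methylene and the alkyne may compete. The fallback sets out from 6 and comes back at 16, closing ring A before the fragments are joined, so that neither the epoxide nor the polyene chain meets gold. 6 is cyclised with Ph3PAuNTf2 in wet CH2Cl2 to (1S,5R)-5-(3-chloroprop-1-en-2-yl)-2-methylcyclopent-2-ene-1-carbaldehyde F9. NaBH4 reduces it to the chloro alcohol F10, because the dizinc reagent would methylenate an aldehyde. F10 is joined with CH2(ZnI)2 (one extra equivalent for the hydroxyl) and 13 under the catalysts of step 7 to give the epoxy alcohol F11. Dess–Martin periodinane buffered with NaHCO3 then gives 16.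

**Further compounds**
F1 | step 9 | carbonyl-ene product, hydroazulen-6-ol bearing a (6R)-7-acetoxy-6-hydroxy-7-methyloct-1-en-2-yl group at C7 | C=C1CC[C@@H](C(=C)CC[C@@H](O)C(C)(C)OC(C)=O)[C@@H](O)[C@@H]2C(C)=CC[C@@H]12
F2 | step 9 | iodomethyl tetrahydrofuran (18 with CH2I in place of the C11 methyl group) | C=C1CC[C@@H]([C@]2(CI)CC[C@H](C(C)(C)OC(C)=O)O2)[C@@H](O)[C@@H]2C(C)=CC[C@@H]12
F3 | step 7 | (5S)-5-(4-hydroxybut-1-en-2-yl)-2-methylcyclohex-2-en-1-one | CC1=CC[C@@H](CC1=O)C(=C)CCO
F4 | step 7 | (5S)-5-(4-iodobut-1-en-2-yl)-2-methylcyclohex-2-en-1-one | CC1=CC[C@@H](CC1=O)C(=C)CCI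
F5 | step 7 | (1S,4S,6S)-4-(4-iodobut-1-en-2-yl)-1-methyl-7-oxabicyclo[4.1.0]heptan-2-one | C=C(CCI)[C@H]1C[C@@H]2O[C@]2(C)C(=O)C1
F6 | step 7 | tosylhydrazone of F5 | C=C(CCI)[C@H]1C[C@@H]2O[C@]2(C)C(=NNS(=O)(=O)c3ccc(C)cc3)C1
F7 | step 7 | (3R)-3-(4-iodobut-1-en-2-yl)hept-5-ynal | O=CC[C@@H](CC#CC)C(=C)CCI
F8 | step 7 | TBS (Z)-enol ether of F7 | CC(C)(C)[Si](C)(C)O/C=C\[C@@H](CC#CC)C(=C)CCI
F9 | step 8 | (1S,5R)-5-(3-chloroprop-1-en-2-yl)-2-methylcyclopent-2-ene-1-carbaldehyde | O=C[C@@H]1C(C)=CC[C@H]1C(=C)CCl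
F10 | step 8 | [(1S,5R)-5-(3-chloroprop-1-en-2-yl)-2-methylcyclopent-2-en-1-yl]methanol | OC[C@@H]1C(C)=CC[C@H]1C(=C)CCl
F11 | step 8 | [(1S,5R)-5-{(5Z)-8-[(2R)-3,3-dimethyloxiran-2-yl]-6-methylocta-1,5-dien-2-yl}-2-methylcyclopent-2-en-1-yl]methanol | OC[C@@H]1C(C)=CC[C@H]1C(=C)CC/C=C(/C)CC[C@H]2OC2(C)C
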